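**Retrosynthetic overview**

1. The target is 2,5,6-tribromo-1-methylgramine N-oxide. The N–O bond is made last from the tertiary amine, the C3–CH2–N unit comes from a 3-carbaldehyde, and C2–Br plus C3–CHO both come from the C2 carbonyl and C3 methylene of an oxindole (bromoformylation).
2. The strategy rests on the benzo ring: Br on C5 and C6 flanked by H on C4 and C7 is the C2=C3(Br)–C4(Br)=C5 diene of 3,4-dibromothiophene 1,1-dioxide. The C3a–C7a bond, with N1 on C7a and an oxidised C2 next to it, is the enamide C4=C5 bond of 1-methyl-1,3-dihydro-2H-pyrrol-2-one.
3. Key disconnection: C3a–C4 and C7–C7a, by [4+2] cycloaddition, loss of SO2 and dehydrogenation, to give 5,6-dibromo-1-methylindolin-2-one.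
4. Ring order: the five-membered lactam ring is bought (N-methylsuccinimide), the benzene ring is built onto it in the key step, and the pyrrole ring becomes aromatic in the bromoformylation.
5. Both partners are made fresh: the dioxide by peracid oxidation of 3,4-dibromothiophene, the enamide by imide reduction and dehydration.

Key step: step 4

Assumption (chemistry): the target is achiral, so no stereocentre has to be set. Compounds 5, 6, 8 and 9 are racemic (one enantiomer drawn for 8 and 9). Adduct 8 is drawn as the endo isomer; the exo isomer would lose SO2 to the same diene 9.

**Route**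

Step 1
Reactants: 1 3,4-dibromothiophene
Product: 3 3,4-dibromothiophene 1,1-dioxide, via thiophene 1-oxide 2 (not isolated)
Conditions: (CF3CO)2O, H2O2 (50% aq.), CH2Cl2, 0 → 25 °C; aq. NaHCO3/Na2SO3 wash, crystallisation, stored cold
Reagents that add atoms: hydrogen peroxide, OO
Why: Electrophilic S-oxidation (thiophene to sulfoxide to sulfone) by trifluoroperacetic acid, formed in the flask from H2O2 and (CF3CO)2O, should overcome the low nucleophilicity of the bromine-deactivated sulfur, and the second oxidation should outrun self-trapping of sulfoxide 2, so the dioxide should be isolable and is used soon after it is made.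

Step 2
Reactants: 4 N-methylsuccinimide
Product: 5 5-hydroxy-1-methylpyrrolidin-2-one (racemic)
Conditions: NaBH4, EtOH, −10 → 0 °C, HCl/EtOH added dropwise (pH 8–9); acetone quench, neutral work-up
Reagents that add atoms: none
Why: Partial hydride reduction of a cyclic imide (Speckamp-type NaBH4 reduction) should stop at the hydroxylactam because the alkoxide does not open in the cold; the symmetric imide poses no regiochemical question, and the new C5 stereocentre is racemic and is destroyed in step 3.

Step 3
Reactants: 5 5-hydroxy-1-methylpyrrolidin-2-one
Product: 7 1-methyl-1,3-dihydro-2H-pyrrol-2-one, via hemiaminal mesylate 6 (not isolated)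
Conditions: MsCl, Et3N, CH2Cl2, −20 → 0 °C; cold dilute aq. citric acid wash, concentrated cold, used at once
Reagents that add atoms: none
Why: O-sulfonylation of the hemiaminal, ionisation to the N-acyliminium ion and loss of the C4 proton (E1-type β-elimination) should give the 4,5-unsaturated enamide as the kinetic product, and the cold, brief procedure with removal of the amine is meant to hold back base-catalysed drift to the conjugated 1,5-dihydro tautomer.

Step 4
Reactants: 3 3,4-dibromothiophene 1,1-dioxide; 7 1-methyl-1,3-dihydro-2H-pyrrol-2-one
Product: 10 5,6-dibromo-1-methylindolin-2-one, via bridged sulfone adduct 8 (not isolated), via cis-dihydroindolinone 9 (not isolated)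
Conditions: 7 (2 equiv), PhMe, 80 °C, 3 added over 4 h; excess 7 evaporated; then DDQ (1.2 equiv), PhMe, 25 °C
Reagents that add atoms: none
Why: The electron-poor cyclic diene of 3 (LUMO lowered by the sulfone and the two bromines) should add across the electron-rich C4=C5 enamide bond of 7 in a concerted, suprafacial inverse-electron-demand [4+2] cycloaddition, the known behaviour of halogenated thiophene 1,1-dioxides towards enol ethers, enamines and related electron-rich alkenes. The six-membered carbocycle closes in this one intermolecular event onto the existing lactam ring, C3a–C4 and C7–C7a forming together to give the 7-thiabicyclo[2.2.1]heptene dioxide 8, which should lose SO2 by cheletropic retro-addition at the reaction temperature to give the cis-fused cyclohexadiene 9. DDQ should then take hydride from C7a (cation stabilised by N1 and the dienyl system) and a proton from C3a, so the two ring-fusion stereocentres, cis because the addition is suprafacial, are transient and none remains in 10. The substitution of the diene is symmetric, so no regiochemical question arises and the bromines arrive on C5 and C6 with C4 and C7 unsubstituted. The step needs three chemoselectivities: reaction of the enamide tautomer and not the conjugated lactam (only the enamide has the high HOMO), cycloaddition ahead of dioxide self-dimerisation (excess 7, slow addition of 3), and dehydrogenation ahead of eliminative opening of the C7a–N1 bond (neutral medium, poor amide leaving group, DDQ added as soon as SO2 evolution ends). Unreacted 7 is removed before the oxidant is added so that DDQ is spent only on 9.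

Step 5
Reactants: 10 5,6-dibromo-1-methylindolin-2-one
Product: 12 2,5,6-tribromo-1-methyl-1H-indole-3-carbaldehyde, via iminium bromide 11 (not isolated)
Conditions: POBr3, DMF, CHCl3, 0 → 60 °C; then ice–water
Reagents that add atoms: N,N-dimethylformamide, CN(C)C=O; phosphoryl bromide, O=P(Br)(Br)Br; water, O
Why: Vilsmeier–Haack haloformylation of an oxindole: the enol of 10 should be formylated at C3 by the bromoiminium reagent from DMF and POBr3, the activated lactam oxygen is replaced by bromide with aromatisation to the indole, and hydrolysis of iminium salt 11 releases the aldehyde while the aryl bromides stay untouched.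

Step 6
Reactants: 12 2,5,6-tribromo-1-methyl-1H-indole-3-carbaldehyde
Product: 14 1-(2,5,6-tribromo-1-methyl-1H-indol-3-yl)-N,N-dimethylmethanamine, via iminium acetate 13 (not isolated)
Conditions: Me2NH (2 M in THF), AcOH, NaBH(OAc)3, ClCH2CH2Cl, 25 °C
Reagents that add atoms: dimethylamine, CNC
Why: Direct reductive amination with NaBH(OAc)3: dimethylamine buffered by AcOH should condense with the aldehyde to iminium ion 13, which the mild hydride reduces faster than the vinylogous-amide aldehyde, while the acidic buffer and room temperature keep free amine from displacing the C2 bromide.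

Step 7
Reactants: 14 1-(2,5,6-tribromo-1-methyl-1H-indol-3-yl)-N,N-dimethylmethanamine
Product: 15 1-(2,5,6-tribromo-1-methyl-1H-indol-3-yl)-N,N-dimethylmethanamine N-oxide (target)
Conditions: mCPBA (1.0 equiv), CH2Cl2, −10 → 0 °C; filtration through basic Al2O3
Reagents that add atoms: 3-chloroperbenzoic acid, O=C(OO)c1cccc(Cl)c1
Why: Peracid N-oxidation of a tertiary amine: the sp3 nitrogen of 14 is by far the most nucleophilic site, the tribrominated indole π-system being much less reactive, so one equivalent of mCPBA in the cold should give the N-oxide, which is kept cold to avoid Meisenheimer rearrangement.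

**Compound list**

1 | 3,4-dibromothiophene | Brc1cscc1Br | starting material
2 | 3,4-dibromothiophene 1-oxide | O=S1C=C(Br)C(Br)=C1 | intermediate (not isolated)
3 | 3,4-dibromothiophene 1,1-dioxide | O=S1(=O)C=C(Br)C(Br)=C1 | intermediate
4 | N-methylsuccinimide (1-methylpyrrolidine-2,5-dione) | CN1C(=O)CCC1=O | starting material
5 | 5-hydroxy-1-methylpyrrolidin-2-one (racemic) | CN1C(O)CCC1=O | intermediate
6 | 1-methyl-5-oxopyrrolidin-2-yl methanesulfonate (racemic) | CN1C(OS(C)(=O)=O)CCC1=O | intermediate (not isolated)
7 | 1-methyl-1,3-dihydro-2H-pyrrol-2-one | CN1C=CCC1=O | intermediate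
8 | endo-5,6-dibromo-1-methyl-1,3,3a,4,7,7a-hexahydro-2H-4,7-epithioindol-2-one 8,8-dioxide (racemic, cis ring fusion, lactam ring anti to the SO2 bridge) | CN1C(=O)C[C@@H]2[C@H]1[C@@H]3C(Br)=C(Br)[C@H]2S3(=O)=O | intermediate (not isolated)
9 | cis-5,6-dibromo-1-methyl-1,3,3a,7a-tetrahydro-2H-indol-2-one (racemic) | CN1C(=O)C[C@@H]2[C@H]1C=C(Br)C(Br)=C2 | intermediate (not isolated)
10 | 5,6-dibromo-1-methylindolin-2-one | CN1C(=O)Cc2cc(Br)c(Br)cc21 | intermediate
11 | [(2,5,6-tribromo-1-methyl-1H-indol-3-yl)methylidene]dimethylammonium bromide | C[N+](C)=Cc1c(Br)n(C)c2cc(Br)c(Br)cc12.[Br-] | intermediate (not isolated)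
12 | 2,5,6-tribromo-1-methyl-1H-indole-3-carbaldehyde | Cn1c(Br)c(C=O)c2cc(Br)c(Br)cc21 | intermediate
13 | [(2,5,6-tribromo-1-methyl-1H-indol-3-yl)methylidene]dimethylammonium acetate | C[N+](C)=Cc1c(Br)n(C)c2cc(Br)c(Br)cc12.CC(=O)[O-] | intermediate (not isolated)
14 | 1-(2,5,6-tribromo-1-methyl-1H-indol-3-yl)-N,N-dimethylmethanamine | Cn1c(Br)c(CN(C)C)c2cc(Br)c(Br)cc21 | intermediate
15 | 1-(2,5,6-tribromo-1-methyl-1H-indol-3-yl)-N,N-dimethylmethanamine N-oxide | Cn1c(Br)c(C[N+](C)(C)[O-])c2cc(Br)c(Br)cc21 | target

**Step count**

Total steps: 7. Longest linear sequence: 6 steps (4 → 5 → 7 → 10 → 12 → 14 → 15); the dioxide branch (1 → 3) joins at step 4.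

**Steps most likely to fail**

Step 4 (key step). What may go wrong is self-dimerisation of the dioxide outrunning the cycloaddition, drift of the enamide into the unreactive conjugated lactam during heating, or aromatisation by eliminative opening of the C7a–N1 bond instead of dehydrogenation. The fallback gives up the cycloaddition and places the bromines by electrophilic substitution on a preformed bicycle. It replaces both partners 3 and 7, so it sets out from no numbered compound but from purchased 6-bromoindoline-2,3-dione F1. Bromination with Br2 in AcOH at 80 °C should go para to N1 and give 5,6-dibromoindoline-2,3-dione F2. N-methylation with MeI and K2CO3 in DMF should give 5,6-dibromo-1-methylindoline-2,3-dione F3. Wolff–Kishner reduction of the C3 carbonyl with N2H4·H2O (hydrazone at 25 °C, then 130 °C) should give the oxindole, so the fallback comes back to the route at 10.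

Step 3. What may go wrong is base-catalysed isomerisation of the enamide to the conjugated 1,5-dihydro tautomer, or self-condensation of the enamide with the N-acyliminium ion. The fallback sets out from 5 and replaces sulfonylation and amine base by a storable N,O-acetal that is cracked without base. MeOH with catalytic pyridinium p-toluenesulfonate at 25 °C should give 5-methoxy-1-methylpyrrolidin-2-one F4. Heating F4 with catalytic NH4Cl at 150 °C while methanol distils off, followed by vacuum distillation, should give the enamide, so the fallback comes back at 7.

Step 6. What may go wrong is addition–elimination of dimethylamine at C2 (a vinylogous acyl bromide) competing with slow iminium formation at the vinylogous-amide aldehyde. The fallback sets out from 10 and avoids both the aldehyde and free secondary amine. POBr3 without DMF in refluxing ClCH2CH2Cl should convert the lactam into 2,5,6-tribromo-1-methyl-1H-indole F5. Mannich aminomethylation of F5 at C3 with dimethyl(methylidene)ammonium iodide in MeCN at 25–60 °C, then basic work-up, should give the tertiary amine, so the fallback passes by 12 and comes back at 14.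

**Further compounds**

F1 | step 4 | 6-bromoindoline-2,3-dione (purchased) | O=C1Nc2cc(Br)ccc2C1=O
F2 | step 4 | 5,6-dibromoindoline-2,3-dione | O=C1Nc2cc(Br)c(Br)cc2C1=O
F3 | step 4 | 5,6-dibromo-1-methylindoline-2,3-dione | CN1C(=O)C(=O)c2cc(Br)c(Br)cc21
F4 | step 3 | 5-methoxy-1-methylpyrrolidin-2-one (racemic) | COC1CCC(=O)N1C
F5 | step 6 | 2,5,6-tribromo-1-methyl-1H-indole | Cn1c(Br)cc2cc(Br)c(Br)cc21
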